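**Retrosynthetic overview**

- The last ring is the cyclohexene C8–C9–C14–C15=C16–C17. Its C15=C16 bond lies between C14 and C17, its C9–C14 bond is shared with the cyclohexane (tether C10–C13) and its C8–C17 bond with the 16-membered lactone. One transannular Diels–Alder reaction of a 24-membered (2E,4Z,6E,8Z,14E,16E,18E,20E)-octaene lactone (diene C14–C17, dienophile C8=C9) therefore gives the 6-6-16 tricycle and sets C8, C9, C14 and C17.
- The 24-membered ring comes from an intramolecular Stille coupling at C7–C8, run as a cascade with the cycloaddition. The acyclic precursor is assembled by esterification (O23–C1) and a site-selective Suzuki coupling (C15–C16).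
- C8–C15 bis(vinyl iodide): from the commercial statin side-chain diol, which supplies C9–C14 and both oxygen stereocenters (C11, C13). A δ-lactone differentiates O11 (methylated) from O13.
- C16–C27 trienyl boronate: from N-Boc-D-alaninol (C26) by crotylboration (C24, C25), allenylzinc propargylation (C22, C23), hydrozirconation and a stannyl/boryl diene linchpin. C1–C7 stannyl trienoic acid: from but-2-yn-1-ol.
- Ring order: temporary oxazolidine, then the 24-membered macrocycle, then cyclohexene, cyclohexane and 16-membered lactone together in the cycloaddition (nothing is closed afterwards); then the C13 carbamate and N-acetyl/25-OH unmasking.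

Key step: step 27

Remark: atom numbers are those of the natural product (C1 lactone carbonyl, C8 quaternary carbon, C9/C14 ring fusion, C23 lactone carbinol, C26 nitrogen-bearing carbon).

**Part A – C8–C15 bis(vinyl iodide)**

Step 1
Reactants: 1 tert-butyl 2-[(4R,6S)-6-(hydroxymethyl)-2,2-dimethyl-1,3-dioxan-4-yl]acetate
Product: 2 tert-butyl 2-[(4R,6S)-6-formyl-2,2-dimethyl-1,3-dioxan-4-yl]acetate
Conditions: Dess–Martin periodinane, pyridine, CH2Cl2, 0 °C → rt; used crude
Reagents that add atoms: none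
Why: Dess–Martin oxidation of a primary alcohol stops at the aldehyde under buffered conditions, so the α-alkoxy stereocenter (C13) should survive.

Step 2
Reactants: 2 tert-butyl 2-[(4R,6S)-6-formyl-2,2-dimethyl-1,3-dioxan-4-yl]acetate
Product: 3 tert-butyl 2-[(4R,6S)-6-[(E)-2-iodoethenyl]-2,2-dimethyl-1,3-dioxan-4-yl]acetate
Conditions: CrCl2, CHI3, THF/1,4-dioxane, 0 °C → rt
Reagents that add atoms: iodoform IC(I)I
Why: Takai olefination should give the (E)-vinyl iodide (C14=C15) through the gem-dichromium reagent, and Cr(II) leaves the ester and acetonide alone.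

Step 3
Reactants: 3 tert-butyl 2-[(4R,6S)-6-[(E)-2-iodoethenyl]-2,2-dimethyl-1,3-dioxan-4-yl]acetate
Product: 4 (4R,6S)-4-hydroxy-6-[(E)-2-iodoethenyl]oxan-2-one
Conditions: TFA, CH2Cl2, trace H2O, 0 °C → rt; toluene azeotrope
Reagents that add atoms: none
Why: Acid cleaves the acetonide and the tert-butyl ester and the freed 13-OH closes the six-membered lactone onto C9 (statin-type lactonization), which leaves 11-OH as the only free hydroxyl without touching a stereocenter.

Step 4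
Reactants: 4 (4R,6S)-4-hydroxy-6-[(E)-2-iodoethenyl]oxan-2-one
Product: 5 (4R,6S)-6-[(E)-2-iodoethenyl]-4-methoxyoxan-2-one
Conditions: Me3OBF4, 1,8-bis(dimethylamino)naphthalene, 4 Å MS, CH2Cl2, rt
Reagents that add atoms: trimethyloxonium tetrafluoroborate C[O+](C)C.F[B-](F)(F)F
Why: O-Methylation with Meerwein salt and a non-nucleophilic base avoids the β-elimination that an alkoxide would cause in a β-oxy lactone.

Step 5
Reactants: 5 (4R,6S)-6-[(E)-2-iodoethenyl]-4-methoxyoxan-2-one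
Product: 6 (3R,5S,6E)-5-hydroxy-7-iodo-N,3-dimethoxy-N-methylhept-6-enamide
Conditions: MeNH(OMe)·HCl, AlMe3, CH2Cl2, 0 °C → rt
Reagents that add atoms: N,O-dimethylhydroxylamine hydrochloride CNOC.Cl
Why: Aluminium amide aminolysis of the lactone gives the Weinreb amide at C9 and frees 13-OH, which completes the O11/O13 differentiation.

Step 6
Reactants: 6 (3R,5S,6E)-5-hydroxy-7-iodo-N,3-dimethoxy-N-methylhept-6-enamide
Product: 7 (3R,5S,6E)-5-[tert-butyl(dimethyl)silyl]oxy-7-iodo-N,3-dimethoxy-N-methylhept-6-enamide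
Conditions: TBSOTf, 2,6-lutidine, CH2Cl2, −78 °C
Reagents that add atoms: tert-butyldimethylsilyl triflate CC(C)(C)[Si](C)(C)OS(=O)(=O)C(F)(F)F
Why: Silylation of the only free hydroxyl gives an allylic ether that is inert to Pd(0), unlike an allylic carbamate.

Step 7
Reactants: 7 (3R,5S,6E)-5-[tert-butyl(dimethyl)silyl]oxy-7-iodo-N,3-dimethoxy-N-methylhept-6-enamide
Product: 8 (3R,5S,6E)-5-[tert-butyl(dimethyl)silyl]oxy-7-iodo-3-methoxyhept-6-enal
Conditions: DIBAL-H, THF, −78 °C; Rochelle salt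
Reagents that add atoms: none
Why: Weinreb amide reduction stops at the aldehyde because the chelated tetrahedral intermediate survives until work-up.

Step 8
Reactants: 8 (3R,5S,6E)-5-[tert-butyl(dimethyl)silyl]oxy-7-iodo-3-methoxyhept-6-enal
Product: 9 tert-butyl-[(1E,3S,5S,7Z)-1,8-diiodo-5-methoxynona-1,7-dien-3-yl]oxy-dimethylsilane
Conditions: EtPPh3Br, n-BuLi, THF; I2, −78 °C; NaHMDS, −20 °C; then 8, −78 → −20 °C
Reagents that add atoms: ethyltriphenylphosphonium bromide CC[P+](c1ccccc1)(c1ccccc1)c1ccccc1.[Br-]; iodine II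
Why: Stork–Zhao olefination with the α-iodoethylidene ylide should place iodine cis to C10, the (Z)-geometry that later makes the C8 methyl cis to H9.

**Part B – C1–C7 stannyl trienoic acid**

Step 9
Reactants: 10 but-2-yn-1-ol
Product: 12 (Z)-3-iodobut-2-en-1-ol, via cyclic vinylalanate 11 (not isolated)
Conditions: NaAlH2(OCH2CH2OMe)2, THF, 0 °C → rt; then I2, −78 → 0 °C
Reagents that add atoms: iodine II
Why: Hydroxyl-directed trans-hydroalumination gives the five-membered oxa-aluminacycle with aluminium on C3, and iodinolysis with retention gives the (Z)-iodide that becomes the 4Z olefin.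

Step 10
Reactants: 12 (Z)-3-iodobut-2-en-1-ol
Product: 14 ethyl (2E,4Z)-5-iodohexa-2,4-dienoate, via (Z)-3-iodobut-2-enal 13 (not isolated)
Conditions: MnO2, Ph3P=CHCO2Et, CH2Cl2, rt
Reagents that add atoms: ethyl (triphenylphosphoranylidene)acetate CCOC(=O)C=P(c1ccccc1)(c1ccccc1)c1ccccc1
Why: Tandem allylic oxidation/Wittig olefination traps the isomerization-prone (Z)-iodoenal as it forms, and the stabilized ylide gives the 2E olefin.

Step 11
Reactants: 14 ethyl (2E,4Z)-5-iodohexa-2,4-dienoate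
Product: 15 ethyl (2E,4Z,6E)-5-methyl-7-(tributylstannyl)hepta-2,4,6-trienoate
Conditions: (E)-Bu3SnCH=CHSnBu3 (3 equiv), PdCl2(MeCN)2 (5 mol %), DMF, rt, dark
Reagents that add atoms: (E)-1,2-bis(tributylstannyl)ethene CCCC[Sn](CCCC)(CCCC)/C=C/[Sn](CCCC)(CCCC)CCCC
Why: Stille coupling proceeds with retention at both partners (4Z and 6E kept), and the excess of distannane suppresses the second coupling.

Step 12
Reactants: 15 ethyl (2E,4Z,6E)-5-methyl-7-(tributylstannyl)hepta-2,4,6-trienoate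
Product: 16 (2E,4Z,6E)-5-methyl-7-(tributylstannyl)hepta-2,4,6-trienoic acid
Conditions: LiOH·H2O, THF/MeOH/H2O, 0 °C → rt; aq. NaHSO4 to pH 4–5
Reagents that add atoms: lithium hydroxide monohydrate [Li+].[OH-].O
Why: Saponification leaves the vinylstannane and the Z olefin untouched, since both are stable to hydroxide and the work-up is only weakly acidic.

**Part C – C16–C19 stannyl/boryl diene linchpin**

Step 13
Reactants: 17 ethyl but-2-ynoate
Product: 18 ethyl (E)-3-(tributylstannyl)but-2-enoate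
Conditions: Bu3SnH, LDA, THF, −20 °C; CuBr·SMe2, −78 °C; then 17, MeOH, −78 °C
Reagents that add atoms: (tributylstannyl)copper(I)–dimethyl sulfide, made in the flask from Bu3SnH CCCC[Sn]([Cu])(CCCC)CCCC.CSC
Why: syn-Stannylcupration of the ynoate with protonation at −78 °C gives the kinetic (E)-β-stannyl enoate (Sn and H cis), which fixes the 18E geometry.

Step 14
Reactants: 18 ethyl (E)-3-(tributylstannyl)but-2-enoate
Product: 19 (E)-3-(tributylstannyl)but-2-en-1-ol
Conditions: DIBAL-H, CH2Cl2, −78 °C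
Reagents that add atoms: none
Why: 1,2-Reduction of the enoate to the allylic alcohol does not affect the vinylstannane.

Step 15
Reactants: 19 (E)-3-(tributylstannyl)but-2-en-1-ol
Product: 20 (E)-3-(tributylstannyl)but-2-enal
Conditions: MnO2, CH2Cl2, rt
Reagents that add atoms: none
Why: Allylic oxidation with MnO2 is neutral and should not isomerize the E olefin.

Step 16
Reactants: 20 (E)-3-(tributylstannyl)but-2-enal
Product: 21 tributyl-[(2E,4E)-5-(4,4,5,5-tetramethyl-1,3,2-dioxaborolan-2-yl)penta-2,4-dien-2-yl]stannane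
Conditions: CrCl2, Cl2CHB(pin), LiI, THF, rt
Reagents that add atoms: 2-(dichloromethyl)-4,4,5,5-tetramethyl-1,3,2-dioxaborolane ClC(Cl)B1OC(C)(C)C(C)(C)O1
Why: Takai–Utimoto boryl-olefination gives the (E)-alkenylboronate (16E), and Cr(II) does not touch the vinylstannane.

**Part D – C16–C27 trienyl boronate**

Step 17
Reactants: 22 tert-butyl N-[(2R)-1-hydroxypropan-2-yl]carbamate (N-Boc-D-alaninol)
Product: 23 tert-butyl N-[(2R)-1-oxopropan-2-yl]carbamate
Conditions: Dess–Martin periodinane, wet CH2Cl2, rt; used at once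
Reagents that add atoms: none
Why: Dess–Martin oxidation gives N-Boc-α-amino aldehydes without epimerization, so C26 keeps its D-alanine configuration.

Step 18
Reactants: 23 tert-butyl N-[(2R)-1-oxopropan-2-yl]carbamate
Product: 24 tert-butyl N-[(2R,3S,4S)-3-hydroxy-4-methylhex-5-en-2-yl]carbamate
Conditions: (E)-crotyl-B(Ipc)2 [trans-2-butene, KOt-Bu, n-BuLi; (−)-Ipc2BOMe; BF3·OEt2], THF, −78 °C; then NaOH, H2O2
Reagents that add atoms: (E)-crotylbis(isopinocampheyl)borane from (+)-α-pinene C/C=C/CB([C@@H]1C[C@@H]2C[C@H]([C@H]1C)C2(C)C)[C@@H]1C[C@@H]2C[C@H]([C@H]1C)C2(C)C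
Why: Brown crotylboration through a chair transition state gives the 24,25-anti product from the (E)-crotyl group, and the reagent from (+)-α-pinene attacks the Si face, which is also the Felkin–Anh face, so C25 is set 25,26-anti in a matched case.

Step 19
Reactants: 24 tert-butyl N-[(2R,3S,4S)-3-hydroxy-4-methylhex-5-en-2-yl]carbamate
Product: 25 tert-butyl (4R,5S)-5-[(2S)-but-3-en-2-yl]-2,2,4-trimethyl-1,3-oxazolidine-3-carboxylate
Conditions: 2,2-dimethoxypropane, BF3·OEt2 (cat.), acetone, rt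
Reagents that add atoms: 2,2-dimethoxypropane COC(C)(C)OC
Why: N,O-Acetalization masks 25-OH and the carbamate N–H in one temporary ring that stands up to organometallic, palladium and fluoride steps.

Step 20
Reactants: 25 tert-butyl (4R,5S)-5-[(2S)-but-3-en-2-yl]-2,2,4-trimethyl-1,3-oxazolidine-3-carboxylate
Product: 26 tert-butyl (4R,5S)-2,2,4-trimethyl-5-[(2R)-1-oxopropan-2-yl]-1,3-oxazolidine-3-carboxylate
Conditions: OsO4 (cat.), NaIO4, 2,6-lutidine, 1,4-dioxane/H2O, rt; used crude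
Reagents that add atoms: sodium periodate [Na+].[O-]I(=O)(=O)=O; osmium tetroxide (catalytic oxygen carrier) O=[Os](=O)(=O)=O
Why: Lemieux–Johnson cleavage of the terminal alkene gives the C23 aldehyde under buffered conditions that should not epimerize C24.

Step 21
Reactants: 27 (2S)-but-3-yn-2-ol
Product: 28 (2S)-but-3-yn-2-yl methanesulfonate
Conditions: MsCl, Et3N, CH2Cl2, −78 → 0 °C
Reagents that add atoms: methanesulfonyl chloride CS(=O)(=O)Cl
Why: O-Sulfonylation does not touch the C–O bond, so the configuration is retained.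

Step 22
Reactants: 26 tert-butyl (4R,5S)-2,2,4-trimethyl-5-[(2R)-1-oxopropan-2-yl]-1,3-oxazolidine-3-carboxylate; 28 (2S)-but-3-yn-2-yl methanesulfonate
Product: 29 tert-butyl (4R,5S)-5-[(2S,3R,4R)-3-hydroxy-4-methylhex-5-yn-2-yl]-2,2,4-trimethyl-1,3-oxazolidine-3-carboxylate
Conditions: Pd(OAc)2 (5 mol %), PPh3 (5 mol %), Et2Zn, THF, −78 → −20 °C
Reagents that add atoms: none
Why: Marshall propargylation (anti-SN2′ oxidative addition, Zn transmetalation, cyclic SE2′ addition of the chiral allenylzinc) gives the anti homopropargylic alcohol, in which the (S)-mesylate sets C22 and the required aldehyde face is the Felkin–Anh face, so C23 is set 23,24-syn in a matched case.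

Step 23
Reactants: 29 tert-butyl (4R,5S)-5-[(2S,3R,4R)-3-hydroxy-4-methylhex-5-yn-2-yl]-2,2,4-trimethyl-1,3-oxazolidine-3-carboxylate
Product: 31 tert-butyl (4R,5S)-5-[(2S,3R,4R,5E)-3-hydroxy-6-iodo-4-methylhex-5-en-2-yl]-2,2,4-trimethyl-1,3-oxazolidine-3-carboxylate, via alkenylzirconocene 30 (not isolated)
Conditions: Cp2Zr(H)Cl (2.5 equiv), THF, rt; then I2, 0 °C
Reagents that add atoms: iodine II
Why: syn-Hydrozirconation puts zirconium on the terminal carbon and iodinolysis with retention gives the (E)-vinyl iodide (20E), with the hydroxyl carried as its zirconium alkoxide.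

Step 24
Reactants: 31 tert-butyl (4R,5S)-5-[(2S,3R,4R,5E)-3-hydroxy-6-iodo-4-methylhex-5-en-2-yl]-2,2,4-trimethyl-1,3-oxazolidine-3-carboxylate; 21 tributyl-[(2E,4E)-5-(4,4,5,5-tetramethyl-1,3,2-dioxaborolan-2-yl)penta-2,4-dien-2-yl]stannane
Product: 32 tert-butyl (4R,5S)-5-[(2S,3R,4R,5E,7E,9E)-3-hydroxy-4,7-dimethyl-10-(4,4,5,5-tetramethyl-1,3,2-dioxaborolan-2-yl)deca-5,7,9-trien-2-yl]-2,2,4-trimethyl-1,3-oxazolidine-3-carboxylate
Conditions: Pd2(dba)3 (5 mol %), AsPh3 (20 mol %), CuI (20 mol %), NMP, rt, dark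
Reagents that add atoms: none
Why: Copper-accelerated Stille coupling joins C19 to C20 with retention at both olefins, and without base or fluoride the pinacol boronate stays intact.

**Part E – union, key step and endgame**

Step 25
Reactants: 32 C16–C27 trienyl boronate (full name in step 24); 9 tert-butyl-[(1E,3S,5S,7Z)-1,8-diiodo-5-methoxynona-1,7-dien-3-yl]oxy-dimethylsilane
Product: 33 C8–C27 seco-alcohol: (8Z)-8-iodo-olefin and (14E,16E,18E,20E)-tetraene with 11-OMe, 13-OTBS, free 23-OH and the N-Boc oxazolidine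
Conditions: Pd(PPh3)4 (10 mol %), TlOEt, THF/H2O (3:1), rt, dark; 9 in slight excess
Reagents that add atoms: none
Why: Thallium-accelerated Suzuki–Miyaura coupling should engage the unhindered (E)-1-iodoalkene (C15) at room temperature and leave the α-methyl-substituted (Z)-iodide (C8) for the ring closure, with retention of all olefin geometries.

Step 26
Reactants: 33 C8–C27 seco-alcohol; 16 (2E,4Z,6E)-5-methyl-7-(tributylstannyl)hepta-2,4,6-trienoic acid
Product: 34 C23 ester of 33 with acid 16 (acyclic C8 iodide/C7 stannane)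
Conditions: 2,4,6-trichlorobenzoyl chloride, Et3N, DMAP, toluene, rt, dark
Reagents that add atoms: none
Why: Yamaguchi esterification acylates 23-OH, the only free hydroxyl, through the mixed anhydride and acylpyridinium, and the vinyl iodide and vinylstannane survive these non-metal conditions.

Step 27
Reactants: 34 C23 ester of 33 with acid 16 (acyclic C8 iodide/C7 stannane)
Product: 36 13-O-TBS-13-O-decarbamoyl-N-deacetyl-N-Boc-N,25-O-isopropylidene-superstolide A, via macrocyclic octaene lactone 35 (not isolated)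
Conditions: Pd2(dba)3·CHCl3 (20 mol %), AsPh3 (80 mol %), i-Pr2NEt, DMF/THF (1:1), 1 mM, rt, dark; then 40 °C until 35 is consumed
Reagents that add atoms: none
Why: Pd(0) inserts into the C8–I bond, the trienylstannane transmetalates and reductive elimination forms C7–C8 with retention, which closes the 24-membered ring by an end-to-end sp2–sp2 Stille macrocyclization and creates the (2E,4Z,6E,8Z)-tetraenoate of 35. In 35 the C8=C9 dienophile, now vinylogously activated by the trienoate, is tied to the C14=C15–C16=C17 diene by the four-carbon C10–C13 tether, so a transannular Diels–Alder reaction (closest known type: transannular and intramolecular [4+2] reactions of polyene macrolactones) should follow at or just above room temperature and form C9–C14 and C8–C17. This one concerted, suprafacial [4+2] closes the cyclohexene, and the same two bonds close the cyclohexane through the tether and contract the 24-membered ring to the 16-membered lactone. The 8Z geometry puts the C8 methyl cis to H9, the 14E,16E diene puts H14 cis to H17, and the endo position of the trienoate branch (C7), which the Z olefin forces on C10 as well, gives the cis ring fusion and relates the two pairs. The π-face is controlled by C11 and C13 through a chair-like tether in which 11-OMe, 13-OTBS and the fully substituted C8 are equatorial and the flat diene is axial. The step needs site selectivity among eight alkenes (only C8=C9 and C14–C17 can reach a six-membered transition state), no cycloaddition before ring closure (in 34 the dienophile is an unactivated vinyl iodide) and high dilution to favour cyclization over oligomerization.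

Step 28
Reactants: 36 13-O-TBS-13-O-decarbamoyl-N-deacetyl-N-Boc-N,25-O-isopropylidene-superstolide A
Product: 37 13-O-decarbamoyl-N-deacetyl-N-Boc-N,25-O-isopropylidene-superstolide A
Conditions: TBAF, AcOH, THF, rt
Reagents that add atoms: none
Why: Buffered fluoride desilylation frees 13-OH while the lactone, the oxazolidine and the polyenes are stable to these near-neutral conditions.

Step 29
Reactants: 37 13-O-decarbamoyl-N-deacetyl-N-Boc-N,25-O-isopropylidene-superstolide A
Product: 39 N-deacetyl-N-Boc-N,25-O-isopropylidene-superstolide A, via N-trichloroacetyl carbamate 38 (not isolated)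
Conditions: Cl3CC(O)NCO, CH2Cl2, 0 °C; then neutral Al2O3, rt
Reagents that add atoms: trichloroacetyl isocyanate O=C=NC(=O)C(Cl)(Cl)Cl
Why: Addition of the only free hydroxyl to the acyl isocyanate and mild cleavage of the trichloroacetyl group on alumina gives the primary carbamate at C13 while 25-OH is still masked.

Step 30
Reactants: 39 N-deacetyl-N-Boc-N,25-O-isopropylidene-superstolide A
Product: 41 superstolide A, via N-deacetylsuperstolide A 40 (not isolated)
Conditions: TMSOTf, 2,6-lutidine, CH2Cl2, 0 °C; MeOH, aq. NH4Cl; then Ac2O, Et3N, MeOH, 0 °C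
Reagents that add atoms: acetic anhydride CC(=O)OC(C)=O
Why: Silyl triflate cleaves the Boc group under buffered, non-protic conditions, the resulting N–H aminal collapses to the amino alcohol, and the amine is then acetylated selectively over the hindered 25-OH and the carbamate NH2.

**Compound list**

1 | tert-butyl 2-[(4R,6S)-6-(hydroxymethyl)-2,2-dimethyl-1,3-dioxan-4-yl]acetate | CC(C)(C)OC(=O)C[C@H]1C[C@@H](CO)OC(C)(C)O1 | starting material
2 | tert-butyl 2-[(4R,6S)-6-formyl-2,2-dimethyl-1,3-dioxan-4-yl]acetate | CC(C)(C)OC(=O)C[C@H]1C[C@@H](C=O)OC(C)(C)O1 | intermediate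
3 | tert-butyl 2-[(4R,6S)-6-[(E)-2-iodoethenyl]-2,2-dimethyl-1,3-dioxan-4-yl]acetate | CC(C)(C)OC(=O)C[C@H]1C[C@@H](/C=C/I)OC(C)(C)O1 | intermediate
4 | (4R,6S)-4-hydroxy-6-[(E)-2-iodoethenyl]oxan-2-one | O=C1C[C@H](O)C[C@@H](/C=C/I)O1 | intermediate
5 | (4R,6S)-6-[(E)-2-iodoethenyl]-4-methoxyoxan-2-one | O=C1C[C@H](OC)C[C@@H](/C=C/I)O1 | intermediate
6 | (3R,5S,6E)-5-hydroxy-7-iodo-N,3-dimethoxy-N-methylhept-6-enamide | CON(C)C(=O)C[C@H](OC)C[C@H](O)/C=C/I | intermediate
7 | (3R,5S,6E)-5-[tert-butyl(dimethyl)silyl]oxy-7-iodo-N,3-dimethoxy-N-methylhept-6-enamide | CON(C)C(=O)C[C@H](OC)C[C@H](O[Si](C)(C)C(C)(C)C)/C=C/I | intermediate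
8 | (3R,5S,6E)-5-[tert-butyl(dimethyl)silyl]oxy-7-iodo-3-methoxyhept-6-enal | O=CC[C@H](OC)C[C@H](O[Si](C)(C)C(C)(C)C)/C=C/I | intermediate
9 | tert-butyl-[(1E,3S,5S,7Z)-1,8-diiodo-5-methoxynona-1,7-dien-3-yl]oxy-dimethylsilane (C8–C15) | C/C(I)=C/C[C@H](OC)C[C@H](O[Si](C)(C)C(C)(C)C)/C=C/I | intermediate
10 | but-2-yn-1-ol | CC#CCO | starting material
11 | sodium 2,2-bis(2-methoxyethoxy)-3-methyl-5H-1,2-oxaaluminol-2-uide (cyclic vinylalanate) | CC1=CCO[Al-]1(OCCOC)OCCOC.[Na+] | intermediate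
12 | (Z)-3-iodobut-2-en-1-ol | C/C(I)=C/CO | intermediate
13 | (Z)-3-iodobut-2-enal | C/C(I)=C/C=O | intermediate
14 | ethyl (2E,4Z)-5-iodohexa-2,4-dienoate | CCOC(=O)/C=C/C=C(C)\I | intermediate
15 | ethyl (2E,4Z,6E)-5-methyl-7-(tributylstannyl)hepta-2,4,6-trienoate | CCOC(=O)/C=C/C=C(C)\C=C\[Sn](CCCC)(CCCC)CCCC | intermediate
16 | (2E,4Z,6E)-5-methyl-7-(tributylstannyl)hepta-2,4,6-trienoic acid (C1–C7) | OC(=O)/C=C/C=C(C)\C=C\[Sn](CCCC)(CCCC)CCCC | intermediate
17 | ethyl but-2-ynoate | CCOC(=O)C#CC | starting material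
18 | ethyl (E)-3-(tributylstannyl)but-2-enoate | CCOC(=O)/C=C(C)/[Sn](CCCC)(CCCC)CCCC | intermediate
19 | (E)-3-(tributylstannyl)but-2-en-1-ol | OC/C=C(C)/[Sn](CCCC)(CCCC)CCCC | intermediate
20 | (E)-3-(tributylstannyl)but-2-enal | O=C/C=C(C)/[Sn](CCCC)(CCCC)CCCC | intermediate
21 | tributyl-[(2E,4E)-5-(4,4,5,5-tetramethyl-1,3,2-dioxaborolan-2-yl)penta-2,4-dien-2-yl]stannane (C16–C19 linchpin) | CC1(C)OB(/C=C/C=C(C)/[Sn](CCCC)(CCCC)CCCC)OC1(C)C | intermediate
22 | tert-butyl N-[(2R)-1-hydroxypropan-2-yl]carbamate (N-Boc-D-alaninol) | C[C@@H](NC(=O)OC(C)(C)C)CO | starting material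
23 | tert-butyl N-[(2R)-1-oxopropan-2-yl]carbamate | C[C@@H](NC(=O)OC(C)(C)C)C=O | intermediate
24 | tert-butyl N-[(2R,3S,4S)-3-hydroxy-4-methylhex-5-en-2-yl]carbamate | C=C[C@H](C)[C@H](O)[C@@H](C)NC(=O)OC(C)(C)C | intermediate
25 | tert-butyl (4R,5S)-5-[(2S)-but-3-en-2-yl]-2,2,4-trimethyl-1,3-oxazolidine-3-carboxylate | C=C[C@H](C)[C@H]1[C@@H](C)N(C(=O)OC(C)(C)C)C(C)(C)O1 | intermediate
26 | tert-butyl (4R,5S)-2,2,4-trimethyl-5-[(2R)-1-oxopropan-2-yl]-1,3-oxazolidine-3-carboxylate | O=C[C@H](C)[C@H]1[C@@H](C)N(C(=O)OC(C)(C)C)C(C)(C)O1 | intermediate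
27 | (2S)-but-3-yn-2-ol | C[C@H](O)C#C | starting material
28 | (2S)-but-3-yn-2-yl methanesulfonate | C[C@H](OS(C)(=O)=O)C#C | intermediate
29 | tert-butyl (4R,5S)-5-[(2S,3R,4R)-3-hydroxy-4-methylhex-5-yn-2-yl]-2,2,4-trimethyl-1,3-oxazolidine-3-carboxylate | C#C[C@@H](C)[C@@H](O)[C@H](C)[C@H]1[C@@H](C)N(C(=O)OC(C)(C)C)C(C)(C)O1 | intermediate
30 | (E)-C20-alkenylzirconocene chloride of 29 with O23 as zirconocene alkoxide (Cp drawn η1) | Cl[Zr](C1C=CC=C1)(C1C=CC=C1)/C=C/[C@@H](C)[C@@H](O[Zr](Cl)(C1C=CC=C1)C1C=CC=C1)[C@H](C)[C@H]2[C@@H](C)N(C(=O)OC(C)(C)C)C(C)(C)O2 | intermediate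
31 | tert-butyl (4R,5S)-5-[(2S,3R,4R,5E)-3-hydroxy-6-iodo-4-methylhex-5-en-2-yl]-2,2,4-trimethyl-1,3-oxazolidine-3-carboxylate | I/C=C/[C@@H](C)[C@@H](O)[C@H](C)[C@H]1[C@@H](C)N(C(=O)OC(C)(C)C)C(C)(C)O1 | intermediate
32 | tert-butyl (4R,5S)-5-[(2S,3R,4R,5E,7E,9E)-3-hydroxy-4,7-dimethyl-10-(4,4,5,5-tetramethyl-1,3,2-dioxaborolan-2-yl)deca-5,7,9-trien-2-yl]-2,2,4-trimethyl-1,3-oxazolidine-3-carboxylate (C16–C27) | CC1(C)OB(/C=C/C=C(C)/C=C/[C@@H](C)[C@@H](O)[C@H](C)[C@H]2[C@@H](C)N(C(=O)OC(C)(C)C)C(C)(C)O2)OC1(C)C | intermediate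
33 | tert-butyl (4R,5S)-5-[(2S,3R,4R,5E,7E,9E,11E,13S,15S,17Z)-13-[tert-butyl(dimethyl)silyl]oxy-3-hydroxy-18-iodo-15-methoxy-4,7-dimethylnonadeca-5,7,9,11,17-pentaen-2-yl]-2,2,4-trimethyl-1,3-oxazolidine-3-carboxylate (C8–C27 seco-alcohol) | C/C(I)=C/C[C@H](OC)C[C@H](O[Si](C)(C)C(C)(C)C)/C=C/C=C/C=C(C)/C=C/[C@@H](C)[C@@H](O)[C@H](C)[C@H]1[C@@H](C)N(C(=O)OC(C)(C)C)C(C)(C)O1 | intermediate
34 | C23 (2E,4Z,6E)-5-methyl-7-(tributylstannyl)hepta-2,4,6-trienoate ester of 33 | C/C(I)=C/C[C@H](OC)C[C@H](O[Si](C)(C)C(C)(C)C)/C=C/C=C/C=C(C)/C=C/[C@@H](C)[C@@H](OC(=O)/C=C/C=C(C)\C=C\[Sn](CCCC)(CCCC)CCCC)[C@H](C)[C@H]1[C@@H](C)N(C(=O)OC(C)(C)C)C(C)(C)O1 | intermediate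
35 | 24-membered (2E,4Z,6E,8Z,14E,16E,18E,20E)-octaene lactone with 11-OMe, 13-OTBS and the N-Boc oxazolidine side chain at C23 | CO[C@@H]1C[C@H](O[Si](C)(C)C(C)(C)C)/C=C/C=C/C=C(C)/C=C/[C@@H](C)[C@H]([C@H](C)[C@H]2[C@@H](C)N(C(=O)OC(C)(C)C)C(C)(C)O2)OC(=O)/C=C/C=C(C)\C=C\C(C)=C/C1 | intermediate
36 | 13-O-TBS-13-O-decarbamoyl-N-deacetyl-N-Boc-N,25-O-isopropylidene-superstolide A | CO[C@@H]1C[C@H](O[Si](C)(C)C(C)(C)C)[C@@H]2C=C[C@@H]3/C=C(C)/C=C/[C@@H](C)[C@H]([C@H](C)[C@H]4[C@@H](C)N(C(=O)OC(C)(C)C)C(C)(C)O4)OC(=O)/C=C/C=C(C)\C=C\[C@]3(C)[C@@H]2C1 | intermediate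
37 | 13-O-decarbamoyl-N-deacetyl-N-Boc-N,25-O-isopropylidene-superstolide A | CO[C@@H]1C[C@H](O)[C@@H]2C=C[C@@H]3/C=C(C)/C=C/[C@@H](C)[C@H]([C@H](C)[C@H]4[C@@H](C)N(C(=O)OC(C)(C)C)C(C)(C)O4)OC(=O)/C=C/C=C(C)\C=C\[C@]3(C)[C@@H]2C1 | intermediate
38 | 13-O-(trichloroacetylcarbamoyl) derivative of 37 | CO[C@@H]1C[C@H](OC(=O)NC(=O)C(Cl)(Cl)Cl)[C@@H]2C=C[C@@H]3/C=C(C)/C=C/[C@@H](C)[C@H]([C@H](C)[C@H]4[C@@H](C)N(C(=O)OC(C)(C)C)C(C)(C)O4)OC(=O)/C=C/C=C(C)\C=C\[C@]3(C)[C@@H]2C1 | intermediate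
39 | N-deacetyl-N-Boc-N,25-O-isopropylidene-superstolide A | CO[C@@H]1C[C@H](OC(N)=O)[C@@H]2C=C[C@@H]3/C=C(C)/C=C/[C@@H](C)[C@H]([C@H](C)[C@H]4[C@@H](C)N(C(=O)OC(C)(C)C)C(C)(C)O4)OC(=O)/C=C/C=C(C)\C=C\[C@]3(C)[C@@H]2C1 | intermediate
40 | N-deacetylsuperstolide A | CO[C@@H]1C[C@H](OC(N)=O)[C@@H]2C=C[C@@H]3/C=C(C)/C=C/[C@@H](C)[C@H]([C@H](C)[C@H](O)[C@@H](C)N)OC(=O)/C=C/C=C(C)\C=C\[C@]3(C)[C@@H]2C1 | intermediate
41 | superstolide A | CO[C@@H]1C[C@H](OC(N)=O)[C@@H]2C=C[C@@H]3/C=C(C)/C=C/[C@@H](C)[C@H]([C@H](C)[C@H](O)[C@@H](C)NC(C)=O)OC(=O)/C=C/C=C(C)\C=C\[C@]3(C)[C@@H]2C1 | target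

**Step count and risks**

Total steps: 30. Longest linear sequence: 14 steps (1 → 41, steps 1–8 and 25–30).

Steps most likely to fail:

1. Step 27 (Stille macrocyclization/transannular Diels–Alder). Oxidative addition and transmetalation at the hindered, α-methyl-substituted (Z)-vinyl iodide may be slow at 1 mM, so protodestannylation and intermolecular coupling could outrun ring closure. The fallback moves the ring-closing bond from C7–C8 to C5–C6; it sets out from 33 and 14 and comes back at 35. Stille coupling of 33 with excess (E)-1,2-bis(tributylstannyl)ethene (Pd2(dba)3, AsPh3, NMP, normal concentration) should give the C6-stannyl (6E,8Z)-diene alcohol F1. Saponification of 14 (LiOH) gives (2E,4Z)-5-iodohexa-2,4-dienoic acid F2. Yamaguchi esterification of F1 with F2 gives the iodide–stannane ester F3. Intramolecular Stille coupling of F3 then joins the activated dienoate iodide (C5) to the unhindered terminal stannane (C6) and gives 35, which goes on to 36 as in step 27.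

2. Step 25 (site-selective Suzuki coupling). Discrimination between the two vinyl iodides of 9 may be incomplete, giving coupling at C8 or at both ends. The fallback installs the second iodide only after the coupling; it sets out from 7 and 32 and comes back at 33. Suzuki coupling of 32 with the mono-iodide 7 (Pd(PPh3)4, TlOEt) gives the Weinreb amide tetraene F4. TESOTf/2,6-lutidine protects 23-OH and gives the triethylsilyl ether F5. DIBAL-H at −78 °C gives the aldehyde F6. Stork–Zhao olefination as in step 8 gives the (Z)-vinyl iodide triethylsilyl ether F7. HF·pyridine/pyridine removes the triethylsilyl group selectively and gives 33.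

3. Step 26 (esterification of the doubly α-branched 23-OH). Acylation may be slow, and during it the DMAP-activated trienoyl group could isomerize at C4=C5 (Z to E) or lose tin. The fallback forms the C2=C3 bond on the ester instead; it sets out from 33 and 12 and comes back at 34. Acylation of 33 with the small diethylphosphonoacetic acid (DCC, DMAP) gives the phosphonoacetate F8. Stille coupling of 12 with excess (E)-1,2-bis(tributylstannyl)ethene gives (2Z,4E)-3-methyl-5-(tributylstannyl)penta-2,4-dien-1-ol F9. MnO2 gives (2Z,4E)-3-methyl-5-(tributylstannyl)penta-2,4-dienal F10. Horner–Wadsworth–Emmons olefination of F8 with F10 under mild LiCl/i-Pr2NEt conditions in MeCN forms the 2E olefin and gives 34.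

**Further compounds**

F1 | step 27 | C6-tributylstannyl (6E,8Z)-diene C6–C27 alcohol (33 with a vinylstannane in place of iodine) | CCCC[Sn](CCCC)(CCCC)/C=C/C(C)=C\C[C@H](OC)C[C@H](O[Si](C)(C)C(C)(C)C)/C=C/C=C/C=C(C)/C=C/[C@@H](C)[C@@H](O)[C@H](C)[C@H]1[C@@H](C)N(C(=O)OC(C)(C)C)C(C)(C)O1
F2 | step 27 | (2E,4Z)-5-iodohexa-2,4-dienoic acid | OC(=O)/C=C/C=C(C)\I
F3 | step 27 | C23 (2E,4Z)-5-iodohexa-2,4-dienoate ester of F1 | CCCC[Sn](CCCC)(CCCC)/C=C/C(C)=C\C[C@H](OC)C[C@H](O[Si](C)(C)C(C)(C)C)/C=C/C=C/C=C(C)/C=C/[C@@H](C)[C@@H](OC(=O)/C=C/C=C(C)\I)[C@H](C)[C@H]1[C@@H](C)N(C(=O)OC(C)(C)C)C(C)(C)O1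
F4 | step 25 | C9 Weinreb amide (14E,16E,18E,20E)-tetraene with free 23-OH | CON(C)C(=O)C[C@H](OC)C[C@H](O[Si](C)(C)C(C)(C)C)/C=C/C=C/C=C(C)/C=C/[C@@H](C)[C@@H](O)[C@H](C)[C@H]1[C@@H](C)N(C(=O)OC(C)(C)C)C(C)(C)O1
F5 | step 25 | 23-O-triethylsilyl ether of F4 | CON(C)C(=O)C[C@H](OC)C[C@H](O[Si](C)(C)C(C)(C)C)/C=C/C=C/C=C(C)/C=C/[C@@H](C)[C@@H](O[Si](CC)(CC)CC)[C@H](C)[C@H]1[C@@H](C)N(C(=O)OC(C)(C)C)C(C)(C)O1
F6 | step 25 | C9 aldehyde from F5 | O=CC[C@H](OC)C[C@H](O[Si](C)(C)C(C)(C)C)/C=C/C=C/C=C(C)/C=C/[C@@H](C)[C@@H](O[Si](CC)(CC)CC)[C@H](C)[C@H]1[C@@H](C)N(C(=O)OC(C)(C)C)C(C)(C)O1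
F7 | step 25 | 23-O-triethylsilyl ether of 33 | C/C(I)=C/C[C@H](OC)C[C@H](O[Si](C)(C)C(C)(C)C)/C=C/C=C/C=C(C)/C=C/[C@@H](C)[C@@H](O[Si](CC)(CC)CC)[C@H](C)[C@H]1[C@@H](C)N(C(=O)OC(C)(C)C)C(C)(C)O1
F8 | step 26 | C23 diethylphosphonoacetate of 33 | C/C(I)=C/C[C@H](OC)C[C@H](O[Si](C)(C)C(C)(C)C)/C=C/C=C/C=C(C)/C=C/[C@@H](C)[C@@H](OC(=O)CP(=O)(OCC)OCC)[C@H](C)[C@H]1[C@@H](C)N(C(=O)OC(C)(C)C)C(C)(C)O1
F9 | step 26 | (2Z,4E)-3-methyl-5-(tributylstannyl)penta-2,4-dien-1-ol | OC/C=C(C)\C=C\[Sn](CCCC)(CCCC)CCCC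
F10 | step 26 | (2Z,4E)-3-methyl-5-(tributylstannyl)penta-2,4-dienal | O=C/C=C(C)\C=C\[Sn](CCCC)(CCCC)CCCC
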